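The numbers were set for the occasion.

The solid reagent tops up its dissolved coupling partner within about 0.385 s, much quicker than the left-handed substrate couples, whose half-life with the partner at solubility is 10.3 s. So while solid remains, you can hold the partner near 0.48 M.

| setting | alder | ash | larch |
|---|---|---|---|
| left-handed substrate | 1.0 M | 1.0 M | 1.0 M |
| solid reagent | 1.00 equiv | 1.50 equiv | 2.00 equiv |
| free catalyst | 6.1 mol% | 6.1 mol% | 6.1 mol% |
| racemization catalyst | 7.5 mol% | 7.5 mol% | 7.5 mol% |
| right-handed substrate | 1.0 M | 1.0 M | 1.0 M |
| time | 20 s | 20 s | 20 s |

1. amount of left-handed product at the end, in percent of the left-handed substrate and right-handed substrate together charged for alder, ash, larch, in this order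
2. how the row runs (rises all the way / falls all the way / rises, then falls / falls, then rises / hardly changes)

- free catalyst is single-handed; left-handed substrate and right-handed substrate are mirror images of each other, charged as a racemate, each of them at the stated concentration
- for a step with 2 of a species take k times the square, and two of it per event
- given per volume of solution although it is solid: solid reagent
- at the start none of the solid reagent is in solution
- a step back or a flat step of under half a point counts as no turn
- "hardly changes" means that all values lie within two and a half points (for a concentration: within two and a half percent of the largest)
- run time (alder): 20 s

    coupling partner + free catalyst + left-handed substrate → free catalyst + left-handed product (k1 = 2.3 /M²/s)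
    left-handed substrate + racemization catalyst ⇌ right-handed substrate + racemization catalyst, rate k2*[racemization catalyst]*[left-handed substrate] forward; the back reaction follows from the equilibrium constant (k2 = 0.71 /M/s)
    2 racemization catalyst → spent catalyst (k3 = 0.43 /M/s)
    solid reagent ⇌ coupling partner, rate k4*(cs4 - [coupling partner]) while solid is left; crystals form when [coupling partner] > cs4 (cs4 = 0.48 M, k4 = 2.6 /s)
    coupling partner + free catalyst + right-handed substrate → free catalyst + right-handed product (k5 = 0.19 /M²/s)

Free catalyst comes back from every turn, so with the partner held, each coupling is pseudo-first-order. The run lasts 1.94 half-lives, so 0.740 M of left-handed substrate couples. The right-handed coupling has the smaller constant and takes 0.105 M. I leave racemization out; the left-handed substrate goes faster than the right-handed, so racemization should feed the left-handed pool from the right-handed one, and my left-handed count errs low, my right-handed count high.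

Now add the partner still dissolved at the end. The solid bill, meaning the solid a run must supply to keep the partner at solubility up to the end, is 1.33 M.

Then turn the one setting, the solid charge, which is counted on the left-handed substrate. Alder holds 1.00 M, less than the bill, so its solid gives out inside the run, the partner falls, and alder ends lower in left-handed product than ash. Ash holds 1.50 M, more than the bill, so by this count its left-handed product comes to 37.0% of both substrates charged. Larch holds 2.00 M, which leaves more solid undissolved and the same 37.0%. My row therefore rises once and then stands flat, and a flat step is no turn.

The forecast reads 57%, 57% and 57%, so hardly changes. Its ground is “I took 1 equiv as 2.0 M”, which by its count leaves solid over in alder too. I differ on that basis, and so on the shape.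

The simulation gives 35.3%, 39.2% and 39.2%: rises all the way.

Alder, charged below the bill of 1.33 M, shows solid at 0% of its charge after 20.0 s with the partner at 0.214 M, while ash, charged above it, shows solid at 10.3% of its charge with the partner at 0.469 M, where charge minus bill gives 11.7%. On larch the same subtraction gives 33.7% of its charge, and its solid stands at 32.7% after 20.0 s.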